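**Retrosynthetic overview**

1. The strategy rests on the butenolide ring O1–C2(=O)–C3(CH3)=C4(CO2H)–C5(H)(C15 chain). The lactone carbonyl C2 and the carboxyl on C4 sit on opposite sides of C3=C4, so the unit C2–C3=C4–C5 is a 2-methyl-2,3-allenoic acid in disguise, with the central allene carbon becoming C4.
2. Key disconnection: O1–C5 and C4–CO2Me are made in one operation by divalent-palladium cyclisation of the (aS)-allenoic acid under CO and methanol. This is the only ring closure, and one acid hydrolysis follows it.
3. The allenoic acid comes from an (R)-propargylic mesylate by zerovalent-palladium anti SN2' carbonylation (CO supplies C2). The (R)-carbinol comes from Noyori transfer hydrogenation of an ynone.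
4. The ynone comes from a ketal-masked C16 keto aldehyde and propynyl Grignard; the C16 chain comes from ω-pentadecalactone and methyl Grignard through a Weinreb amide.

Key step: step 10

Remark: the sense of induction in step 7 is assigned by analogy with other alkynyl ketones (alkynyl in the place usually taken by aryl). The configuration of 10 would be confirmed through its Mosher esters and the antipodal catalyst used if required. The axis of 13 is written (aS), which is P helicity.

**Route**

Step 1
Reactants: 1 ω-pentadecalactone (oxacyclohexadecan-2-one)
Product: 2 15-hydroxy-N-methoxy-N-methylpentadecanamide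
Conditions: MeNH(OMe)·HCl, i-PrMgCl, THF, −15 → 0 °C; aq NH4Cl
Reagents that add atoms: N,O-dimethylhydroxylamine hydrochloride, CNOC.Cl
Why: The chloromagnesium amide of N,O-dimethylhydroxylamine should open the lactone by acyl substitution (Weinreb amide formation from an ester), and the amide formed is inert to further attack.

Step 2
Reactants: 2 15-hydroxy-N-methoxy-N-methylpentadecanamide; 3 methylmagnesium bromide
Product: 4 16-hydroxyhexadecan-2-one
Conditions: MeMgBr (3 equiv), THF, 0 °C → rt; aq NH4Cl
Reagents that add atoms: methylmagnesium bromide 3, C[Mg]Br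
Why: Weinreb ketone synthesis; one equivalent of Grignard reagent is spent on the hydroxyl, and the chelated tetrahedral adduct should release the methyl ketone only on work-up, so no tertiary alcohol is expected.

Step 3
Reactants: 4 16-hydroxyhexadecan-2-one
Product: 5 14-(2-methyl-1,3-dioxolan-2-yl)tetradecan-1-ol
Conditions: HOCH2CH2OH, p-toluenesulfonic acid (cat.), toluene, reflux, Dean–Stark
Reagents that add atoms: ethylene glycol, OCCO
Why: Acid-catalysed ketalisation with azeotropic removal of water should mask the ketone against the later Grignard addition and transfer hydrogenation.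

Step 4
Reactants: 5 14-(2-methyl-1,3-dioxolan-2-yl)tetradecan-1-ol
Product: 6 14-(2-methyl-1,3-dioxolan-2-yl)tetradecanal
Conditions: (COCl)2, DMSO, CH2Cl2, −78 °C; Et3N, → 0 °C
Reagents that add atoms: none
Why: Swern oxidation should stop at the aldehyde, and its basic, anhydrous conditions leave the dioxolane untouched.

Step 5
Reactants: 6 14-(2-methyl-1,3-dioxolan-2-yl)tetradecanal; 7 1-propynylmagnesium bromide
Product: 8 (±)-17-(2-methyl-1,3-dioxolan-2-yl)heptadec-2-yn-4-ol
Conditions: THF, −78 → 0 °C; aq NH4Cl
Reagents that add atoms: 1-propynylmagnesium bromide 7, CC#C[Mg]Br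
Why: Grignard addition of the alkynyl nucleophile to the aldehyde should give the racemic carbinol, whose configuration is set afresh in step 7.

Step 6
Reactants: 8 (±)-17-(2-methyl-1,3-dioxolan-2-yl)heptadec-2-yn-4-ol
Product: 9 17-(2-methyl-1,3-dioxolan-2-yl)heptadec-2-yn-4-one
Conditions: (n-Pr)4N[RuO4] (5 mol %), N-methylmorpholine N-oxide, 4 Å MS, CH2Cl2, rt
Reagents that add atoms: none
Why: Ley–Griffith oxidation of the activated propargylic alcohol should give the ynone under neutral conditions that spare the ketal.

Step 7
Reactants: 9 17-(2-methyl-1,3-dioxolan-2-yl)heptadec-2-yn-4-one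
Product: 10 (R)-17-(2-methyl-1,3-dioxolan-2-yl)heptadec-2-yn-4-ol
Conditions: RuCl[(R,R)-TsDPEN](p-cymene) (1 mol %; TsDPEN = N-tosyl-1,2-diphenylethylenediamine), i-PrOH, rt
Reagents that add atoms: none
Why: Noyori asymmetric transfer hydrogenation; hydride and proton are delivered from the ruthenium amine complex in a six-membered transition state in which the alkynyl group takes the place of an aryl group, so the (R,R) ligand should set the R carbinol, and the reduction of an ynone in 2-propanol is practically irreversible.

Step 8
Reactants: 10 (R)-17-(2-methyl-1,3-dioxolan-2-yl)heptadec-2-yn-4-ol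
Product: 11 (R)-17-(2-methyl-1,3-dioxolan-2-yl)heptadec-2-yn-4-yl methanesulfonate
Conditions: MsCl, Et3N, CH2Cl2, −78 → −20 °C; used without chromatography
Reagents that add atoms: methanesulfonyl chloride, CS(=O)(=O)Cl
Why: Sulfonylation occurs at oxygen only, so the C–O bond and the R configuration are expected to be preserved.

Step 9
Reactants: 11 (R)-17-(2-methyl-1,3-dioxolan-2-yl)heptadec-2-yn-4-yl methanesulfonate; 12 carbon monoxide
Product: 13 (aS)-2-methyl-17-(2-methyl-1,3-dioxolan-2-yl)heptadeca-2,3-dienoic acid
Conditions: Pd(PPh3)4 (5 mol %), CO (1 atm), 2,6-lutidine (1.2 equiv), THF–H2O (10:1), rt; work-up at pH 4–5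
Reagents that add atoms: carbon monoxide 12, [C-]#[O+]; water, O
Why: Zerovalent palladium should displace the mesylate in an anti SN2' sense to give an allenylpalladium, CO insertion with retention and capture of the acylpalladium by water then give the allenoic acid (the known hydroxycarbonylation of enantioenriched propargylic mesylates), so the R centre is translated into the aS axis while the lutidine takes up the sulfonic acid and protects the ketal.

Step 10
Reactants: 13 (aS)-2-methyl-17-(2-methyl-1,3-dioxolan-2-yl)heptadeca-2,3-dienoic acid; 12 carbon monoxide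
Product: 14 methyl (S)-4-methyl-2-[13-(2-methyl-1,3-dioxolan-2-yl)tridecyl]-5-oxo-2,5-dihydrofuran-3-carboxylate
Conditions: Pd(O2CCF3)2 (5 mol %), p-benzoquinone (1.5 equiv), NaOAc (0.2 equiv), CO (1 atm), MeOH–THF (1:1), −20 °C → rt
Reagents that add atoms: carbon monoxide 12, [C-]#[O+]; methanol, CO
Why: Proposed new method: divalent palladium should bind the terminal π bond of the allene (future C4=C5) on the face turned away from the carboxyl, and the carboxylate oxygen then adds to C5 anti to the metal, forming O1–C5 and leaving a 4-palladated butenolide, a vinylpalladium with no β-hydride path; CO inserts into the C4–Pd bond, methanol cleaves the acylpalladium to the methyl ester, and benzoquinone returns the zerovalent palladium released to the divalent state. The closest known reaction types are the oxidative cyclisation–methoxycarbonylation of allenes and alkynes carrying a tethered oxygen or nitrogen nucleophile (divalent palladium, CO, methanol, reoxidant) and the divalent-palladium cyclisation–coupling of optically active 2,3-allenoic acids, where the same 4-palladated butenolide is intercepted by allyl halides or alkenes with transfer of the axial chirality; trapping it with CO is the extension proposed. The butenolide ring closes in a formally 5-endo-trig mode, which is easy here because the π lobes of C4=C5 lie in the plane that holds the C2 carboxyl, so the oxygen reaches C5 without strain. The new stereocentre C5 is controlled by the allene axis alone: the carboxyl can reach only one face of C5, so the aS axis should give S at C5, the carbinol configuration of 10 being inverted overall. The step needs carbonylation of the vinylpalladium to outrun protonolysis and oxidative dimerisation, and it needs the allene not to racemise before closure; the CO atmosphere, methanol as cosolvent, acetate buffering, absence of halide and low temperature serve the first, and the 2-methyl group, which blocks tautomerisation to a dienoate, serves the second. The regiochemistry (oxygen to the allene terminus, carbonyl to the central carbon) follows from the tether, and the remote dioxolane is inert.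

Step 11
Reactants: 14 methyl (S)-4-methyl-2-[13-(2-methyl-1,3-dioxolan-2-yl)tridecyl]-5-oxo-2,5-dihydrofuran-3-carboxylate
Product: 16 (S)-4-methyl-5-oxo-2-(14-oxopentadecyl)-2,5-dihydrofuran-3-carboxylic acid, via keto methyl ester 15 (not isolated)
Conditions: 3 M aq HCl–1,4-dioxane (1:1), rt, then 65 °C
Reagents that add atoms: water, O
Why: Aqueous acid should hydrolyse the dioxolane at room temperature and then the methyl ester on warming by acyl–oxygen cleavage, while the five-membered lactone is thermodynamically retained and the absence of base protects the acidic C5–H from furanolate formation.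

**Compound list**

1 | ω-pentadecalactone (oxacyclohexadecan-2-one) | O=C1CCCCCCCCCCCCCCO1 | starting material
2 | 15-hydroxy-N-methoxy-N-methylpentadecanamide | CON(C)C(=O)CCCCCCCCCCCCCCO | intermediate
3 | methylmagnesium bromide | C[Mg]Br | starting material
4 | 16-hydroxyhexadecan-2-one | CC(=O)CCCCCCCCCCCCCCO | intermediate
5 | 14-(2-methyl-1,3-dioxolan-2-yl)tetradecan-1-ol | CC1(CCCCCCCCCCCCCCO)OCCO1 | intermediate
6 | 14-(2-methyl-1,3-dioxolan-2-yl)tetradecanal | CC1(CCCCCCCCCCCCCC=O)OCCO1 | intermediate
7 | 1-propynylmagnesium bromide | CC#C[Mg]Br | starting material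
8 | (±)-17-(2-methyl-1,3-dioxolan-2-yl)heptadec-2-yn-4-ol | CC#CC(O)CCCCCCCCCCCCCC1(C)OCCO1 | intermediate
9 | 17-(2-methyl-1,3-dioxolan-2-yl)heptadec-2-yn-4-one | CC#CC(=O)CCCCCCCCCCCCCC1(C)OCCO1 | intermediate
10 | (R)-17-(2-methyl-1,3-dioxolan-2-yl)heptadec-2-yn-4-ol | CC#C[C@H](O)CCCCCCCCCCCCCC1(C)OCCO1 | intermediate
11 | (R)-17-(2-methyl-1,3-dioxolan-2-yl)heptadec-2-yn-4-yl methanesulfonate | CC#C[C@H](OS(C)(=O)=O)CCCCCCCCCCCCCC1(C)OCCO1 | intermediate
12 | carbon monoxide | [C-]#[O+] | starting material
13 | (aS)-2-methyl-17-(2-methyl-1,3-dioxolan-2-yl)heptadeca-2,3-dienoic acid | CC(C(=O)O)=[C@]=C([H])CCCCCCCCCCCCCC1(C)OCCO1 | intermediate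
14 | methyl (S)-4-methyl-2-[13-(2-methyl-1,3-dioxolan-2-yl)tridecyl]-5-oxo-2,5-dihydrofuran-3-carboxylate | CC1(CCCCCCCCCCCCC[C@@H]2OC(=O)C(C)=C2C(=O)OC)OCCO1 | intermediate
15 | methyl (S)-4-methyl-5-oxo-2-(14-oxopentadecyl)-2,5-dihydrofuran-3-carboxylate (keto methyl ester) | CC(=O)CCCCCCCCCCCCC[C@@H]1OC(=O)C(C)=C1C(=O)OC | intermediate
16 | (S)-4-methyl-5-oxo-2-(14-oxopentadecyl)-2,5-dihydrofuran-3-carboxylic acid (CNP0240323.2) | CC(=O)CCCCCCCCCCCCC[C@@H]1OC(=O)C(C)=C1C(=O)O | target

**Totals**

Total step count: 11. Longest linear sequence: 11 steps, from ω-pentadecalactone 1.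

**Steps most likely to fail**

1. Step 10 (proposed new method). The vinylpalladium may be captured by a proton or by a second allene instead of by CO. The reaction may also enter through a methoxycarbonylpalladium and a π-allyl intermediate, which would erode the transfer of chirality to C5. Fallback with known chemistry, setting out from allenoic acid 13: iodolactonisation with N-iodosuccinimide (MeCN, 0 °C, a little NaHCO3) should give (S)-4-iodo-3-methyl-5-[13-(2-methyl-1,3-dioxolan-2-yl)tridecyl]furan-2(5H)-one F1. Iodine and carboxylate add anti across the terminal allene bond, the same stereochemical course as intended for palladium. Alkoxycarbonylation of the vinyl iodide under zerovalent-palladium catalysis (PdCl2(PPh3)2, CO 1 atm, MeOH, NaOAc, 50 °C) then comes back to the route at ester 14.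

2. Step 9. Axial purity may be lost through SN2' exchange of the allenylpalladium with zerovalent palladium. The free allenoic acid may also cycloisomerise early to the 4-unsubstituted butenolide, and the ketal may be lost if the sulfonic acid is not fully buffered. Fallback, setting out from mesylate 11 and CO 12: carbonylation in the presence of 2-(trimethylsilyl)ethanol in place of water (Pd(PPh3)4, CO 1 atm, THF, rt) should give 2-(trimethylsilyl)ethyl (aS)-2-methyl-17-(2-methyl-1,3-dioxolan-2-yl)heptadeca-2,3-dienoate F2. This neutral ester cannot lactonise and can be purified. Fluoride cleavage (Bu4NF, THF, 0 °C) then releases the acid and comes back to the route at 13.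

3. Step 11. Hot acid may enolise the lactone toward the 2-hydroxyfuran and erode the C5 configuration, or the hindered conjugated ester may hydrolyse too slowly. Fallback, setting out from allenoic acid 13: the acid is taken to the (S)-4-iodobutenolide F1 as described under the first fallback. The iodide is carbonylated in the presence of 4-methoxybenzyl alcohol (PdCl2(PPh3)2, CO 1 atm, NaOAc, toluene, 60 °C) to give 4-methoxybenzyl (S)-4-methyl-2-[13-(2-methyl-1,3-dioxolan-2-yl)tridecyl]-5-oxo-2,5-dihydrofuran-3-carboxylate F3. Trifluoroacetic acid with anisole in CH2Cl2 at 0 °C, followed by addition of water, cleaves the benzylic ester by ionisation and removes the dioxolane without heating. This comes back to the route at target 16.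

**Further compounds**

F1 | step 10 | (S)-4-iodo-3-methyl-5-[13-(2-methyl-1,3-dioxolan-2-yl)tridecyl]furan-2(5H)-one | CC1(CCCCCCCCCCCCC[C@@H]2OC(=O)C(C)=C2I)OCCO1
F2 | step 9 | 2-(trimethylsilyl)ethyl (aS)-2-methyl-17-(2-methyl-1,3-dioxolan-2-yl)heptadeca-2,3-dienoate | CC(C(=O)OCC[Si](C)(C)C)=[C@]=C([H])CCCCCCCCCCCCCC1(C)OCCO1
F3 | step 11 | 4-methoxybenzyl (S)-4-methyl-2-[13-(2-methyl-1,3-dioxolan-2-yl)tridecyl]-5-oxo-2,5-dihydrofuran-3-carboxylate | CC1(CCCCCCCCCCCCC[C@@H]2OC(=O)C(C)=C2C(=O)OCc3ccc(OC)cc3)OCCO1
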